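**Two ratios.** The ratio c(G)/c(Z) in the flask with 0.037 M of E, early and late, is what I want, and two earlier runs are what I have.

| flask | E | remark | time |
|---|---|---|---|
| west | 0.018 M | run made earlier |  |
| south-east | 0.028 M | run made earlier |  |
| flask | 0.037 M |  | 4.0 h |

| run | time / h | G / % | Z / % |
|---|---|---|---|
| west | 0.333 | 9.1 | 23.4 |
| west | 1.00 | 5.4 | 61.8 |
| west | 2.00 | 2.6 | 87.0 |
| west | 3.00 | 1.5 | 94.7 |
| west | 4.00 | 0.1 | 98.7 |
| south-east | 0.833 | 6.1 | 54.6 |
| south-east | 1.50 | 3.1 | 76.7 |
| south-east | 2.50 | 0.7 | 91.2 |
| south-east | 3.00 | 0.2 | 95.6 |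
| south-east | 4.00 | 0.5 | 98.3 |

(each reading ± 0.5 percentage points)

- ratio of G to Z at 2.0 min
- ratio of G to Z at 4.0 h



**Main step.** I begin with one step, G going to Z, and call everything not yet Z the unfinished pool. The pool falls at a reading of 0.988 h⁻¹ in west and 1.08 h⁻¹ in south-east, so I carry the mean, 1.03 h⁻¹, to the flask. The G share, c(G) over the unfinished pool, reads 0.136 in the middle readings, a quasi-steady share. If Z comes from G, G clears at 7.58 h⁻¹, faster than the pool falls, so G can follow the pool.

**Late ratio.** Carrying the mean pool of the two runs forward from their readings at 3.00 h gives 1.73 % at 4.0 h. With Z taken as the whole charge, the ratio is 0.00235; taking that pool out of Z gives 0.00240.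

**Early ratio.** Now I add the feed from E. G rises along a nearly straight line while Z collects behind it, so the ratio is 2 over k times time, 7.92. Going round again for the bend in that line gives 7.54, my figure. One unseen step before G would turn the 2 into 3, giving 11.9, but the readings begin too late to show this.

The forecast gives 5 and 0.0022, and says of the early value: “This is very uncertain because it is extrapolated before the first reading.” The flask gives 10.8 and 0.00255.

    G → Z (k = 0.00210 s⁻¹)
    E → J (k = 0.00820 s⁻¹)
    E ⇌ X (K = 6.80, k = 0.150 s⁻¹)
    J ⇌ L (K = 1.70, k = 0.00760 s⁻¹)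
    L → G (k = 0.0230 s⁻¹)
    X ⇌ D (K = 2.60, k = 0.00620 s⁻¹)

**Neighbour flask.** At 4.00 h the flask holds G at 0.133 of its pool of E, G, X, J, D and L, against my share of 0.136. Early, the flask's ratio times k times time is 2.72, above 2 and below 3. The neighbour flask holds 0.063 M of E, with all else unchanged. Its pool is 1.87 % and its Z is 98.1 %, so my share gives 0.00259. The neighbour flask itself gives 0.00255.

The data come from a simulation with constants of no real substance.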